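A one-step world has the target climbing to its final amount and staying there, but the amber run climbs to 28.0 % and then sags, so I follow two fractions left: the part of the rise still to come and the part of the plateau still kept.

| flask | starting material | protic impurity | remark | time |
|---|---|---|---|---|
| violet | 0.23 M | 0.15 M | run made earlier |  |
| amber | 0.23 M | 0.35 M | run made earlier |  |
| teal | 0.35 M | 0.23 M | run made earlier |  |
| flask | 0.23 M | 0.230 M |  | 15 h |

| run | time / h | target / % |
|---|---|---|
| violet | 0.833 | 20.5 |
| violet | 1.33 | 26.3 |
| violet | 2.50 | 29.0 |
| violet | 5.00 | 28.7 |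
| violet | 10.0 | 27.4 |
| violet | 20.0 | 26.8 |
| amber | 0.833 | 19.1 |
| amber | 1.33 | 24.9 |
| amber | 2.50 | 28.0 |
| amber | 5.00 | 27.3 |
| amber | 10.0 | 25.9 |
| amber | 20.0 | 22.1 |
| teal | 0.833 | 19.6 |
| teal | 1.50 | 26.2 |
| teal | 4.00 | 28.2 |
| teal | 8.00 | 27.8 |
| teal | 20.0 | 25.2 |

(each reading ± 0.5 percentage points)

- the moment within 15 h at which there is most target
- the amount of target, in percent of the starting material charged, at that time

- the numbers in the tables scatter with a standard deviation of 0.5 percentage points

The amber sag from 27.3 % to 22.1 % reads as a pseudo-first-order loss of 0.0141 h⁻¹. Extrapolated back, it gives the amber run a plateau of 29.3 %, and since 15.0 % of that is still missing there at 1.33 h, I read a rise constant of 1.43 h⁻¹ and take both over to the flask. The violet sag is slower, so I scale the loss with impurity, which gives 0.00926 h⁻¹ for the flask. The drain number, the loss constant over the rise constant, is then 0.00649: the share of plateau lost per rise time. I put the flask's peak about where the fraction of rise left equals this number, at 3.53 h, with 28.2 %. As a test, the teal run has the flask's impurity but more starting material, and the number takes its 27.8 % at 8.00 h to 24.9 % at 20.0 h, where 25.2 % was read.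

The forecast says 3.5 h (2.6 h to 4.6 h) and 28.5 % (27.9 % to 29.1 %), adding “the maximum is very flat”; my height lies 0.30 points lower.

The flask gives 28.7 % at 3.07 h.

    isomer of the product B ⇌ starting material (k = 0.0190 min⁻¹)
    starting material + protic impurity → quenched substrate (k = 0.0800 M⁻¹ min⁻¹)
    starting material ⇌ target (K = 31.0, k = 0.0180 min⁻¹)
    target ⇌ isomer of the product A (K = 1.50, k = 0.0290 min⁻¹)
    isomer of the product A ⇌ isomer of the product B (K = 0.450, k = 0.0150 min⁻¹)
    starting material → decomposition product (k = 6.90 × 10⁻⁵ min⁻¹)

In the flask, target turns into isomer of the product A with a forward half-life of 0.40 h, short against the 15 h allowed, and target is 31.5 % of target and both isomers at 3.07 h and 31.7 % at 15.0 h. The drain number takes the flask's peak to 25.7 % at 15 h, where the flask holds 25.8 %. For the neighbour with 0.92 M of impurity, the number grows to 0.0260, from which I reckon 16.8 % of target at 15 h; that neighbour holds 15.7 %.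

All runs are calculated on assumed constants; scatter was added.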